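**Retrosynthetic overview**
1. Ester C–O bond: the target comes from dotriacontanoic acid and tyrosol. The phenol is masked as a benzyl ether that is removed last.
2. The C32 acid comes from 11-oxodotriacontanoic acid (C=O to CH2, Wolff–Kishner), which comes from the 9-en-11-one ester and, before that, the 9-hydroxy-11-oxo ester.
3. Key C9–C10 bond: crossed boron aldol of tricosan-2-one (C23, enolate on the CH3 side) with methyl 9-oxononanoate (C9).
4. Tricosan-2-one comes from behenic acid (Weinreb amide, then MeMgBr). Methyl 9-oxononanoate comes from methyl oleate (ozonolysis).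
5. No ring is formed; the only ring, the arene, is bought with tyrosol.

Assumption: the target has no stereocentre and is achiral, so there is no enantiomer to select. The acyl chain is read as the unbranched C32 (dotriacontanoyl) chain.

**Step 1**
Reactants: 1 docosanoic (behenic) acid
Product: 3 N-methoxy-N-methyldocosanamide, via docosanoyl chloride 2 (not isolated)
Conditions: SOCl2 (1.5 equiv), cat. DMF, toluene, 70 °C, evaporate; MeNH(OMe)·HCl (1.2 equiv), pyridine (2.5 equiv), CH2Cl2, 0 °C → rt
Reagents that add atoms: N,O-dimethylhydroxylamine hydrochloride, CNOC.Cl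
Why: Acid chloride formation followed by N-acylation (Nahm–Weinreb amide synthesis) is high-yielding for fatty acids, warm toluene keeps the C22 acid dissolved, and pyridine is too weak a base to form ketene.

**Step 2**
Reactants: 3 N-methoxy-N-methyldocosanamide
Product: 5 tricosan-2-one, via magnesium hemiaminal chelate 4 (not isolated)
Conditions: MeMgBr (1.5 equiv, 3 M in Et2O), THF, 0 °C → rt; 1 M HCl
Reagents that add atoms: methylmagnesium bromide, C[Mg]Br
Why: In the Weinreb ketone synthesis the Mg-chelated tetrahedral adduct survives until the acidic quench, so exactly one methyl group is delivered and no tertiary alcohol forms.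

**Step 3**
Reactants: 6 methyl oleate
Product: 8 methyl 9-oxononanoate, via secondary ozonide 7 (not isolated)
Conditions: O3, CH2Cl2, −78 °C; N2 purge; PPh3 (1.05 equiv), −78 °C → rt; vacuum distillation
Reagents that add atoms: ozone, [O-][O+]=O
Why: Ozonolysis (Criegee mechanism) with reductive PPh3 work-up cleaves the only C=C to two aldehydes without touching the ester, and the aldehyde ester is separated from the more volatile nonanal by distillation.

**Step 4 (key step)**
Reactants: 5 tricosan-2-one; 8 methyl 9-oxononanoate
Product: 11 methyl 9-hydroxy-11-oxodotriacontanoate (racemic), via boron enolate 9 (not isolated), via boron aldolate 10 (not isolated)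
Conditions: Cy2BCl (1.3 equiv), Et3N (1.5 equiv), CH2Cl2 (0.05 M), 0 °C, 1 h; 8 (1.3 equiv), −20 → 0 °C; MeOH, pH 7 buffer, 30% H2O2, 0 °C → rt
Reagents that add atoms: none
Why: In this boron-mediated crossed aldol addition, Cy2BCl/Et3N enolises the methyl ketone on the unhindered CH3 side, and the preformed enolate adds (Zimmerman–Traxler) to the aldehyde rather than the ester to forge C9–C10; the new C9 carbinol centre is racemic and is erased in step 5.

**Step 5**
Reactants: 11 methyl 9-hydroxy-11-oxodotriacontanoate
Product: 13 methyl (E)-11-oxodotriacont-9-enoate, via β-mesyloxy ketone 12 (not isolated)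
Conditions: MsCl (1.5 equiv), Et3N (4 equiv), CH2Cl2, 0 °C → rt
Reagents that add atoms: none
Why: Mesylation followed by E1cB elimination of the β-mesyloxy ketone gives the conjugated (E)-enone under mild basic conditions that avoid retro-aldol cleavage and leave the ester intact.

**Step 6**
Reactants: 13 methyl (E)-11-oxodotriacont-9-enoate
Product: 14 methyl 11-oxodotriacontanoate
Conditions: H2 (1 atm), 10% Pd/C, EtOAc–THF, 40 °C
Reagents that add atoms: none
Why: Heterogeneous catalytic hydrogenation saturates the conjugated C=C, while a dialkyl ketone and a methyl ester are inert to Pd/C at 1 atm.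

**Step 7**
Reactants: 14 methyl 11-oxodotriacontanoate
Product: 15 11-oxodotriacontanoic acid
Conditions: KOH (3 equiv), THF–MeOH–H2O, 60 °C; 2 M HCl
Reagents that add atoms: potassium hydroxide, [K+].[OH-]
Why: Saponification (BAc2 ester hydrolysis) is done before the hydrazine step so that the ester cannot be diverted into an acyl hydrazide.

**Step 8**
Reactants: 15 11-oxodotriacontanoic acid
Product: 17 dotriacontanoic acid, via hydrazone 16 (not isolated)
Conditions: N2H4·H2O (5 equiv), KOH (5 equiv), diethylene glycol, 130 °C, 2 h; distil to 200 °C, 5 h; hot 2 M HCl; recrystallise (toluene)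
Reagents that add atoms: none
Why: The Wolff–Kishner reduction (Huang-Minlon modification) is the classical way to turn long-chain keto acids into the saturated acids, and the carboxylate is the only other function and is inert.

**Step 9**
Reactants: 18 tyrosol, 4-(2-hydroxyethyl)phenol
Product: 19 2-[4-(benzyloxy)phenyl]ethanol
Conditions: BnBr (1.05 equiv), K2CO3 (1.5 equiv), acetone, reflux
Reagents that add atoms: benzyl bromide, BrCc1ccccc1
Why: In this Williamson ether synthesis K2CO3 deprotonates only the phenol (pKa about 10) and not the primary alcohol (pKa about 16), so O-benzylation is chemoselective.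

**Step 10**
Reactants: 17 dotriacontanoic acid; 19 2-[4-(benzyloxy)phenyl]ethanol
Product: 21 2-[4-(benzyloxy)phenyl]ethyl dotriacontanoate, via dotriacontanoyl chloride 20 (not isolated)
Conditions: SOCl2 (3 equiv), cat. DMF, toluene, 80 °C, evaporate; 19 (1.1 equiv), pyridine (3 equiv), DMAP (0.1 equiv), toluene, 60 °C
Reagents that add atoms: none
Why: DMAP-catalysed acylation of the only free OH by the acid chloride runs in warm toluene, where the waxy C32 acyl component is soluble, and pyridine avoids ketene dimer formation.

**Step 11**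
Reactants: 21 2-[4-(benzyloxy)phenyl]ethyl dotriacontanoate
Product: 22 Basalethanolide A, 2-(4-hydroxyphenyl)ethyl dotriacontanoate
Conditions: H2 (1 atm), 10% Pd/C, THF–EtOAc, 40 °C
Reagents that add atoms: none
Why: Catalytic hydrogenolysis cleaves the benzylic aryl benzyl ether under neutral conditions, whereas the ester C–O bond is homobenzylic and is not cleaved.

**Compound list**
1 | docosanoic (behenic) acid | CCCCCCCCCCCCCCCCCCCCCC(=O)O | starting material
2 | docosanoyl chloride | CCCCCCCCCCCCCCCCCCCCCC(=O)Cl | intermediate
3 | N-methoxy-N-methyldocosanamide | CCCCCCCCCCCCCCCCCCCCCC(=O)N(C)OC | intermediate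
4 | magnesium hemiaminal chelate: bromomagnesium 2-[methoxy(methyl)amino]tricosan-2-olate (racemic) | CCCCCCCCCCCCCCCCCCCCCC(C)(O[Mg]Br)N(C)OC | intermediate
5 | tricosan-2-one | CCCCCCCCCCCCCCCCCCCCCC(C)=O | intermediate
6 | methyl oleate, methyl (Z)-octadec-9-enoate | CCCCCCCC/C=C\CCCCCCCC(=O)OC | starting material
7 | secondary ozonide: methyl 8-(5-octyl-1,2,4-trioxolan-3-yl)octanoate (cis/trans mixture) | CCCCCCCCC1OOC(CCCCCCCC(=O)OC)O1 | intermediate
8 | methyl 9-oxononanoate | O=CCCCCCCCC(=O)OC | intermediate
9 | boron enolate: dicyclohexyl(tricos-1-en-2-yloxy)borane | CCCCCCCCCCCCCCCCCCCCCC(=C)OB(C1CCCCC1)C1CCCCC1 | intermediate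
10 | boron aldolate: methyl 9-[(dicyclohexylboranyl)oxy]-11-oxodotriacontanoate (racemic) | CCCCCCCCCCCCCCCCCCCCCC(=O)CC(CCCCCCCC(=O)OC)OB(C1CCCCC1)C1CCCCC1 | intermediate
11 | methyl 9-hydroxy-11-oxodotriacontanoate (racemic) | CCCCCCCCCCCCCCCCCCCCCC(=O)CC(O)CCCCCCCC(=O)OC | intermediate
12 | β-mesyloxy ketone: methyl 9-(methanesulfonyloxy)-11-oxodotriacontanoate (racemic) | CCCCCCCCCCCCCCCCCCCCCC(=O)CC(CCCCCCCC(=O)OC)OS(C)(=O)=O | intermediate
13 | methyl (E)-11-oxodotriacont-9-enoate | CCCCCCCCCCCCCCCCCCCCCC(=O)/C=C/CCCCCCCC(=O)OC | intermediate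
14 | methyl 11-oxodotriacontanoate | CCCCCCCCCCCCCCCCCCCCCC(=O)CCCCCCCCCC(=O)OC | intermediate
15 | 11-oxodotriacontanoic acid | CCCCCCCCCCCCCCCCCCCCCC(=O)CCCCCCCCCC(=O)O | intermediate
16 | hydrazone: 11-hydrazinylidenedotriacontanoic acid (present as its K salt) | CCCCCCCCCCCCCCCCCCCCCC(=NN)CCCCCCCCCC(=O)O | intermediate
17 | dotriacontanoic (lacceroic) acid | CCCCCCCCCCCCCCCCCCCCCCCCCCCCCCCC(=O)O | intermediate
18 | tyrosol, 4-(2-hydroxyethyl)phenol | OCCc1ccc(O)cc1 | starting material
19 | 2-[4-(benzyloxy)phenyl]ethanol | OCCc1ccc(OCc2ccccc2)cc1 | intermediate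
20 | dotriacontanoyl chloride | CCCCCCCCCCCCCCCCCCCCCCCCCCCCCCCC(=O)Cl | intermediate
21 | 2-[4-(benzyloxy)phenyl]ethyl dotriacontanoate | CCCCCCCCCCCCCCCCCCCCCCCCCCCCCCCC(=O)OCCc1ccc(OCc2ccccc2)cc1 | intermediate
22 | Basalethanolide A, 2-(4-hydroxyphenyl)ethyl dotriacontanoate (achiral) | CCCCCCCCCCCCCCCCCCCCCCCCCCCCCCCC(=O)OCCc1ccc(O)cc1 | target

**Total step count:** 11.
**Longest linear sequence:** 9 steps (steps 1, 2, 4, 5, 6, 7, 8, 10, 11, from behenic acid 1). Steps 3 and 9 are side branches.

**Three steps most likely to fail**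

Step 4. The waxy C23 ketone may crystallise from cold CH2Cl2 before enolisation is complete. Any enolisation at C3 would give a branched aldol that is hard to remove.

The fallback sets out from docosanoyl chloride 2 (it also uses aldehyde 8) and comes back to the route at keto acid 15. It keeps the carbonyl-condensation logic but fixes the nucleophilic site with a second activating group. Every operation runs at or above room temperature.

Chloride 2 is C-acylated with Meldrum's acid (pyridine, CH2Cl2, 0 °C → rt) to give 5-(1-hydroxydocosylidene)-2,2-dimethyl-1,3-dioxane-4,6-dione F1. Refluxing methanol turns this into methyl 3-oxotetracosanoate F2. Knoevenagel condensation of F2 with 8 (cat. piperidinium acetate, toluene, 4 Å sieves) gives dimethyl 2-docosanoylundec-2-enedioate F3 as an E/Z mixture. Hydrogenation (H2, Pd/C, EtOAc) gives dimethyl 2-docosanoylundecanedioate F4. Refluxing AcOH/6 M HCl hydrolyses both esters to 2-docosanoylundecanedioic acid F5, which decarboxylates in the same pot to 15.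

Step 8. The potassium soap of a C32 acid can foam and gel in glycol at 200 °C. Residual ketone or azine co-crystallises with 17.

The fallback sets out from keto ester 14 and comes back at acid 17. It replaces the strongly basic high-temperature reduction with a Mozingo thioacetal desulfurisation.

Keto ester 14 with ethane-1,2-dithiol and BF3·OEt2 (CH2Cl2, rt) gives methyl 10-(2-henicosyl-1,3-dithiolan-2-yl)decanoate F6. Raney nickel in refluxing EtOH–THF gives methyl dotriacontanoate F7. Saponification (KOH, THF–MeOH–H2O, 60 °C, then HCl) gives 17.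

Step 10. The very low solubility of 17 and of its chloride can leave unreacted or rehydrolysed acid that is hard to separate from 21.

The fallback sets out from acid 17 (with unprotected tyrosol 18) and comes back at the target 22, so steps 9 to 11 are skipped. It is a Mitsunobu esterification (PPh3, DIAD, THF–toluene, 45 °C), which activates the primary alcohol instead of the acid. The carboxylic acid (pKa about 5) outcompetes the phenol (pKa about 10) as the nucleophile, and the phenol OH is not displaced. New compounds on this way: none F0.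

**Further compounds**
F1 | step 4 | 5-(1-hydroxydocosylidene)-2,2-dimethyl-1,3-dioxane-4,6-dione | CCCCCCCCCCCCCCCCCCCCCC(O)=C1C(=O)OC(C)(C)OC1=O
F2 | step 4 | methyl 3-oxotetracosanoate | CCCCCCCCCCCCCCCCCCCCCC(=O)CC(=O)OC
F3 | step 4 | dimethyl 2-docosanoylundec-2-enedioate | CCCCCCCCCCCCCCCCCCCCCC(=O)C(=CCCCCCCCC(=O)OC)C(=O)OC
F4 | step 4 | dimethyl 2-docosanoylundecanedioate | CCCCCCCCCCCCCCCCCCCCCC(=O)C(CCCCCCCCC(=O)OC)C(=O)OC
F5 | step 4 | 2-docosanoylundecanedioic acid | CCCCCCCCCCCCCCCCCCCCCC(=O)C(CCCCCCCCC(=O)O)C(=O)O
F6 | step 8 | methyl 10-(2-henicosyl-1,3-dithiolan-2-yl)decanoate | CCCCCCCCCCCCCCCCCCCCCC1(CCCCCCCCCC(=O)OC)SCCS1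
F7 | step 8 | methyl dotriacontanoate | CCCCCCCCCCCCCCCCCCCCCCCCCCCCCCCC(=O)OC
F0 | step 10 | none | none
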